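**Strategy.** The route rests on cutting the ketone carbon from C3 of the pyridone ring. C3 lies between the C2 lactam carbonyl and the C4 enol oxygen, so the ring is a cyclic vinylogous acid. Its own oxygens (N1–O and C4–O) first pick up the trienoyl group from the carbodiimide-activated acid, and 4-dimethylaminopyridine then shuttles the acyl group from these oxygen esters to C3, where it is locked as the hydrogen-bonded 3-acyl-4-hydroxy chelate. In one operation the silyl-protected (R)-trienoic acid and the 1,4-dihydroxy-2-pyridone, free at both ring oxygens, are joined; the precursor is a mixture of O-acyl esters that converges on one C-acyl product.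

Key step: step 14

Remark: the cyclohexane is read from the SMILES as a cis-1,4-diol (both oxygens on one ring face, the pyridone carbon trans to the secondary oxygen) and the side-chain centre as R; compounds 1, 2, 4, 10, 12, 15 and 17 are taken as commercial.

Step 1
Reactants: 1 (R)-4-benzyloxazolidin-2-one; 2 butanoyl chloride
Product: 3 (R)-4-benzyl-3-butanoyloxazolidin-2-one
Conditions: Et3N, DMAP (cat.), CH2Cl2, 0 °C → rt
Reagents that add atoms: none
Why: DMAP-catalysed N-acylation of the oxazolidinone by the acid chloride should give the imide without touching the auxiliary stereocentre.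

Step 2
Reactants: 3 (R)-4-benzyl-3-butanoyloxazolidin-2-one; 4 1,3,5-trioxane
Product: 6 (R)-4-benzyl-3-[(S)-2-(hydroxymethyl)butanoyl]oxazolidin-2-one, via titanium (Z)-enolate 5 (not isolated)
Conditions: TiCl4, iPr2NEt, CH2Cl2, 0 °C; then 4, TiCl4, 0 °C; aq. NH4Cl
Reagents that add atoms: none
Why: Titanium-enolate hydroxymethylation of an N-acyl oxazolidinone (Evans aldol-type addition to formaldehyde released from trioxane) should occur on the face of the chelated (Z)-enolate 5 opposite the C4 benzyl group, which sets the (S) centre that becomes C8 of the target (R there only because the CIP priorities change).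

Step 3
Reactants: 6 (R)-4-benzyl-3-[(S)-2-(hydroxymethyl)butanoyl]oxazolidin-2-one
Product: 7 (R)-4-benzyl-3-[(S)-2-(tert-butyldimethylsilyloxymethyl)butanoyl]oxazolidin-2-one
Conditions: TBSCl, imidazole, DMF, rt
Reagents that add atoms: tert-butyldimethylsilyl chloride, CC(C)(C)[Si](C)(C)Cl
Why: Imidazole-mediated silylation of the primary alcohol should protect it for the reduction, oxidation and olefination steps without base strong enough for retro-aldol cleavage.

Step 4
Reactants: 7 (R)-4-benzyl-3-[(S)-2-(tert-butyldimethylsilyloxymethyl)butanoyl]oxazolidin-2-one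
Product: 8 (R)-2-(tert-butyldimethylsilyloxymethyl)butan-1-ol
Conditions: LiBH4, H2O (1 equiv), Et2O, 0 °C
Reagents that add atoms: none
Why: Reductive cleavage of the N-acyl oxazolidinone with lithium borohydride at the exocyclic carbonyl should release the primary alcohol and the auxiliary without affecting the stereocentre.

Step 5
Reactants: 8 (R)-2-(tert-butyldimethylsilyloxymethyl)butan-1-ol
Product: 9 (S)-2-(tert-butyldimethylsilyloxymethyl)butanal
Conditions: TEMPO (cat.), PhI(OAc)2, CH2Cl2, rt
Reagents that add atoms: none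
Why: The TEMPO/PhI(OAc)2 oxidation stops at the aldehyde and is non-basic, so the α-stereocentre should survive if the crude aldehyde is used at once.

Step 6
Reactants: 9 (S)-2-(tert-butyldimethylsilyloxymethyl)butanal; 10 (triphenylphosphoranylidene)acetaldehyde
Product: 11 (2E,4R)-4-(tert-butyldimethylsilyloxymethyl)hex-2-enal
Conditions: toluene, 80 °C
Reagents that add atoms: none
Why: Wittig olefination with the stabilised formyl ylide should give the E-enal, since the weakly basic ylide reacts faster with the saturated aldehyde than with the conjugated product.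

Step 7
Reactants: 11 (2E,4R)-4-(tert-butyldimethylsilyloxymethyl)hex-2-enal; 12 triethyl 4-phosphonocrotonate
Product: 13 ethyl (2E,4E,6E,8R)-8-(tert-butyldimethylsilyloxymethyl)deca-2,4,6-trienoate
Conditions: LiHMDS, THF, −78 °C; then 11, −78 → 0 °C
Reagents that add atoms: none
Why: Horner–Wadsworth–Emmons olefination with the lithiated phosphonocrotonate should form the new C4=C5 bond E-selectively while the two existing E double bonds are carried through unchanged.

Step 8
Reactants: 13 ethyl (2E,4E,6E,8R)-8-(tert-butyldimethylsilyloxymethyl)deca-2,4,6-trienoate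
Product: 14 (2E,4E,6E,8R)-8-(tert-butyldimethylsilyloxymethyl)deca-2,4,6-trienoic acid
Conditions: LiOH·H2O, THF/MeOH/H2O, rt; then aq. HCl to pH 4, 0 °C
Reagents that add atoms: lithium hydroxide, [Li+].[OH-]
Why: Ester saponification should leave the primary silyl ether and the triene geometry intact under these mild aqueous conditions.

Step 9
Reactants: 15 5-bromo-2,4-dichloropyridine
Product: 16 2,4-bis(benzyloxy)-5-bromopyridine
Conditions: BnOH, NaH, THF, 0 °C; then 15, DMF, 80 °C
Reagents that add atoms: benzyl alcohol, OCc1ccccc1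
Why: Double nucleophilic aromatic substitution (addition–elimination) should replace the C4 and then the C2 chloride, both activated by the ring nitrogen, while the unactivated C5 bromide stays.

Step 10
Reactants: 16 2,4-bis(benzyloxy)-5-bromopyridine; 17 4-(tert-butyldimethylsilyloxy)cyclohexan-1-one
Product: 19 cis-1-[4,6-bis(benzyloxy)pyridin-3-yl]-4-(tert-butyldimethylsilyloxy)cyclohexan-1-ol, via aryllithium 18 (not isolated)
Conditions: n-BuLi, THF, −78 °C; then 17, −78 °C; H2O
Reagents that add atoms: none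
Why: Bromine–lithium exchange followed by 1,2-addition to the ketone, in which the hindered ortho-benzyloxy aryllithium should prefer equatorial attack on the chair with equatorial OTBS, placing the aryl group equatorial and the new hydroxyl axial and cis to OTBS; the minor trans isomer should be removable by chromatography.

Step 11
Reactants: 19 cis-1-[4,6-bis(benzyloxy)pyridin-3-yl]-4-(tert-butyldimethylsilyloxy)cyclohexan-1-ol
Product: 20 2,4-bis(benzyloxy)-5-[cis-4-(tert-butyldimethylsilyloxy)-1-(triethylsilyloxy)cyclohexyl]pyridine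
Conditions: TESOTf, 2,6-lutidine, CH2Cl2, −78 → 0 °C
Reagents that add atoms: triethylsilyl trifluoromethanesulfonate, CC[Si](CC)(CC)OS(=O)(=O)C(F)(F)F
Why: Silyl triflate silylation should cap the hindered tertiary alcohol, so that it cannot later trap the acyl group from the neighbouring C4 oxygen or ionise.

Step 12
Reactants: 20 2,4-bis(benzyloxy)-5-[cis-4-(tert-butyldimethylsilyloxy)-1-(triethylsilyloxy)cyclohexyl]pyridine
Product: 21 2,4-bis(benzyloxy)-5-[cis-4-(tert-butyldimethylsilyloxy)-1-(triethylsilyloxy)cyclohexyl]pyridine 1-oxide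
Conditions: mCPBA, CH2Cl2, 0 °C → rt
Reagents that add atoms: 3-chloroperbenzoic acid, O=C(OO)c1cccc(Cl)c1
Why: Peracid N-oxidation of the pyridine nitrogen, the only oxidisable site, should install the N–O bond while the molecule still has no alkene; the 2-benzyloxy N-oxide is a masked 1-hydroxy-2-pyridone.

Step 13
Reactants: 21 2,4-bis(benzyloxy)-5-[cis-4-(tert-butyldimethylsilyloxy)-1-(triethylsilyloxy)cyclohexyl]pyridine 1-oxide
Product: 22 1,4-dihydroxy-5-[cis-4-(tert-butyldimethylsilyloxy)-1-(triethylsilyloxy)cyclohexyl]pyridin-2(1H)-one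
Conditions: H2 (1 atm), Pd/C, EtOAc, rt
Reagents that add atoms: none
Why: Hydrogenolysis of both benzyl ethers should unmask the 2-hydroxypyridine N-oxide, which tautomerises to the 1-hydroxy-2-pyridone; stopping at two equivalents of hydrogen in a neutral aprotic solvent should keep the N–O bond and the silyl ethers.

Step 14
Reactants: 14 (2E,4E,6E,8R)-8-(tert-butyldimethylsilyloxymethyl)deca-2,4,6-trienoic acid; 22 1,4-dihydroxy-5-[cis-4-(tert-butyldimethylsilyloxy)-1-(triethylsilyloxy)cyclohexyl]pyridin-2(1H)-one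
Product: 25 3-[(2E,4E,6E,8R)-8-(tert-butyldimethylsilyloxymethyl)deca-2,4,6-trienoyl]-1,4-dihydroxy-5-[cis-4-(tert-butyldimethylsilyloxy)-1-(triethylsilyloxy)cyclohexyl]pyridin-2(1H)-one, via N-acyloxy ester 23 (not isolated), via C4-O enol ester 24 (not isolated)
Conditions: DCC, DMAP (2.5 equiv), CH2Cl2, 0 °C → rt
Reagents that add atoms: none
Why: DCC converts acid 14 into the O-acylisourea and DMAP into the N-acylpyridinium ion, which acylates the two acidic oxygens of 22 (N1–O and C4–O) to give the active esters 23 and 24; because both are esters of good leaving groups (pKa about 6), DMAP re-forms the acylpyridinium ion from either, and C3 of the 4-oxido-2-pyridone, flanked by the C2 carbonyl and C4–O, attacks it irreversibly, so the O-acyl mixture should drain into the single C3 ketone 25, held as its DMAP salt and as the O4–H···O=C chelate. The closest known reaction type is the carbodiimide/DMAP acylation with 1,3 O→C acyl shift (Fries-type, Steglich-type acyl transfer) of 4-hydroxy-2-pyridones, 4-hydroxy-2-pyrones, tetramic acids and cyclic 1,3-diones. No ring is closed and no stereocentre is formed; C8 and the ring centres are untouched and the all-E triene is remote from the reacting acyl carbon. The step needs C- over O-acylation and 1,2- over conjugate attack: the first is secured by the reversibility of every O-acylation (the tertiary alcohol next to C4–O, the only hydroxyl that could trap the acyl group for good, is a triethylsilyl ether and the other alcohols are silyl ethers), the second by the hard acyl carbon of the acylpyridinium ion.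

Step 15
Reactants: 25 3-[(2E,4E,6E,8R)-8-(tert-butyldimethylsilyloxymethyl)deca-2,4,6-trienoyl]-1,4-dihydroxy-5-[cis-4-(tert-butyldimethylsilyloxy)-1-(triethylsilyloxy)cyclohexyl]pyridin-2(1H)-one
Product: 26 3-[(2E,4E,6E,8R)-8-(hydroxymethyl)deca-2,4,6-trienoyl]-1,4-dihydroxy-5-(cis-1,4-dihydroxycyclohexyl)pyridin-2(1H)-one
Conditions: HF·pyridine, pyridine, THF, 0 °C → rt
Reagents that add atoms: none
Why: Fluoride-mediated desilylation with pyridine-buffered HF should remove the two tert-butyldimethylsilyl ethers and the tertiary triethylsilyl ether without ionising the tertiary carbinol or touching the trienone and the N–O bond.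

**Compound list**

1 | (R)-4-benzyloxazolidin-2-one | O=C1N[C@H](Cc2ccccc2)CO1 | starting material
2 | butanoyl chloride | CCCC(=O)Cl | starting material
3 | (R)-4-benzyl-3-butanoyloxazolidin-2-one | CCCC(=O)N1[C@H](Cc2ccccc2)COC1=O | intermediate
4 | 1,3,5-trioxane | C1OCOCO1 | starting material
5 | trichlorotitanium (Z)-enolate of 3 | CC/C=C(\O[Ti](Cl)(Cl)Cl)N1[C@H](Cc2ccccc2)COC1=O | intermediate
6 | (R)-4-benzyl-3-[(S)-2-(hydroxymethyl)butanoyl]oxazolidin-2-one | CC[C@H](C(=O)N1[C@H](Cc2ccccc2)COC1=O)CO | intermediate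
7 | (R)-4-benzyl-3-[(S)-2-(tert-butyldimethylsilyloxymethyl)butanoyl]oxazolidin-2-one | CC[C@H](C(=O)N1[C@H](Cc2ccccc2)COC1=O)CO[Si](C)(C)C(C)(C)C | intermediate
8 | (R)-2-(tert-butyldimethylsilyloxymethyl)butan-1-ol | CC[C@H](CO)CO[Si](C)(C)C(C)(C)C | intermediate
9 | (S)-2-(tert-butyldimethylsilyloxymethyl)butanal | CC[C@H](C=O)CO[Si](C)(C)C(C)(C)C | intermediate
10 | (triphenylphosphoranylidene)acetaldehyde | O=CC=P(c1ccccc1)(c1ccccc1)c1ccccc1 | starting material
11 | (2E,4R)-4-(tert-butyldimethylsilyloxymethyl)hex-2-enal | CC[C@H](/C=C/C=O)CO[Si](C)(C)C(C)(C)C | intermediate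
12 | triethyl 4-phosphonocrotonate, ethyl (E)-4-(diethoxyphosphoryl)but-2-enoate | CCOC(=O)/C=C/CP(=O)(OCC)OCC | starting material
13 | ethyl (2E,4E,6E,8R)-8-(tert-butyldimethylsilyloxymethyl)deca-2,4,6-trienoate | CC[C@H](/C=C/C=C/C=C/C(=O)OCC)CO[Si](C)(C)C(C)(C)C | intermediate
14 | (2E,4E,6E,8R)-8-(tert-butyldimethylsilyloxymethyl)deca-2,4,6-trienoic acid | CC[C@H](/C=C/C=C/C=C/C(=O)O)CO[Si](C)(C)C(C)(C)C | intermediate
15 | 5-bromo-2,4-dichloropyridine | Clc1cc(Cl)c(Br)cn1 | starting material
16 | 2,4-bis(benzyloxy)-5-bromopyridine | Brc1cnc(OCc2ccccc2)cc1OCc1ccccc1 | intermediate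
17 | 4-(tert-butyldimethylsilyloxy)cyclohexan-1-one | O=C1CCC(O[Si](C)(C)C(C)(C)C)CC1 | starting material
18 | [4,6-bis(benzyloxy)pyridin-3-yl]lithium | [Li]c1cnc(OCc2ccccc2)cc1OCc1ccccc1 | intermediate
19 | cis-1-[4,6-bis(benzyloxy)pyridin-3-yl]-4-(tert-butyldimethylsilyloxy)cyclohexan-1-ol (OH and OTBS on the same face) | c1ccccc1COc1cc(OCc2ccccc2)c(cn1)[C@]3(O)CC[C@@H](O[Si](C)(C)C(C)(C)C)CC3 | intermediate
20 | 2,4-bis(benzyloxy)-5-[cis-4-(tert-butyldimethylsilyloxy)-1-(triethylsilyloxy)cyclohexyl]pyridine | c1ccccc1COc1cc(OCc2ccccc2)c(cn1)[C@]3(O[Si](CC)(CC)CC)CC[C@@H](O[Si](C)(C)C(C)(C)C)CC3 | intermediate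
21 | 2,4-bis(benzyloxy)-5-[cis-4-(tert-butyldimethylsilyloxy)-1-(triethylsilyloxy)cyclohexyl]pyridine 1-oxide | c1ccccc1COc1cc(OCc2ccccc2)c(c[n+]1[O-])[C@]3(O[Si](CC)(CC)CC)CC[C@@H](O[Si](C)(C)C(C)(C)C)CC3 | intermediate
22 | 1,4-dihydroxy-5-[cis-4-(tert-butyldimethylsilyloxy)-1-(triethylsilyloxy)cyclohexyl]pyridin-2(1H)-one | O=c1cc(O)c(cn1O)[C@]3(O[Si](CC)(CC)CC)CC[C@@H](O[Si](C)(C)C(C)(C)C)CC3 | intermediate
23 | N1–O trienoyl ester of 22 (1-acyloxy-4-hydroxy-2-pyridone) | CC[C@H](/C=C/C=C/C=C/C(=O)On1cc([C@]3(O[Si](CC)(CC)CC)CC[C@@H](O[Si](C)(C)C(C)(C)C)CC3)c(O)cc1=O)CO[Si](C)(C)C(C)(C)C | intermediate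
24 | C4–O trienoyl enol ester of 22 (4-acyloxy-1-hydroxy-2-pyridone) | CC[C@H](/C=C/C=C/C=C/C(=O)Oc1cc(=O)n(O)cc1[C@]3(O[Si](CC)(CC)CC)CC[C@@H](O[Si](C)(C)C(C)(C)C)CC3)CO[Si](C)(C)C(C)(C)C | intermediate
25 | 3-[(2E,4E,6E,8R)-8-(tert-butyldimethylsilyloxymethyl)deca-2,4,6-trienoyl]-1,4-dihydroxy-5-[cis-4-(tert-butyldimethylsilyloxy)-1-(triethylsilyloxy)cyclohexyl]pyridin-2(1H)-one | CC[C@H](/C=C/C=C/C=C/C(=O)c1c(O)c([C@]3(O[Si](CC)(CC)CC)CC[C@@H](O[Si](C)(C)C(C)(C)C)CC3)cn(O)c1=O)CO[Si](C)(C)C(C)(C)C | intermediate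
26 | 3-[(2E,4E,6E,8R)-8-(hydroxymethyl)deca-2,4,6-trienoyl]-1,4-dihydroxy-5-(cis-1,4-dihydroxycyclohexyl)pyridin-2(1H)-one | CC[C@H](/C=C/C=C/C=C/C(=O)c1c(O)c([C@]2(O)CC[C@@H](O)CC2)cn(O)c1=O)CO | target

**Totals.** Total step count: 15. Longest linear sequence: 10 steps (steps 1–8, 14, 15).

**Steps most likely to fail**

Step 14. The acyl group may stay parked on the N-oxygen, or the N-acyloxy ester and the trienoyl pyridinium ion may be consumed by side reactions before the hand-over to C3. The fallback sets out from 20 and returns at 25; it takes the N-oxygen out of the acyl-transfer step and installs it afterwards. Compound 20 is hydrogenolysed directly (H2, Pd/C, EtOAc), without N-oxidation, to 4-hydroxy-5-[cis-4-(tert-butyldimethylsilyloxy)-1-(triethylsilyloxy)cyclohexyl]pyridin-2(1H)-one F1. Carbodiimide/DMAP acylation of this N–H pyridone with acid 14 (DCC, DMAP, CH2Cl2) should give the N–H 3-trienoyl-4-hydroxypyridone F2. Persilylation (HMDS, TMSCl) should give the 2,4-bis(trimethylsilyloxy)pyridine F3, which is oxidised at nitrogen with MoO5·pyridine·HMPA (CH2Cl2, rt) and hydrolysed on aqueous work-up to 25.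

Step 10. Facial selectivity of the addition may be poor (axial against equatorial attack, and reaction through the conformer with axial OTBS), and the aryllithium may enolise the ketone. The fallback sets out from 16 and returns at 19; it separates carbon–carbon bond formation from the setting of the ring configuration. Aryllithium 18 (from 16, n-BuLi, THF, −78 °C) is added to 1,4-dioxaspiro[4.5]decan-8-one, where no stereo question arises, to give 8-[4,6-bis(benzyloxy)pyridin-3-yl]-1,4-dioxaspiro[4.5]decan-8-ol F4. Ketal hydrolysis (PPTS, acetone/H2O, 50 °C) should give 4-[4,6-bis(benzyloxy)pyridin-3-yl]-4-hydroxycyclohexan-1-one F5. NaBH4 (MeOH, −40 °C) should attack axially on the chair with the aryl group equatorial and give the equatorial secondary alcohol, cis-1-[4,6-bis(benzyloxy)pyridin-3-yl]cyclohexane-1,4-diol F6. Selective silylation of the secondary hydroxyl (TBSCl, imidazole, DMF) gives 19.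

Step 6. The α-stereocentre of aldehyde 9 may epimerise at 80 °C, and the product enal may be homologated a second time. The fallback sets out from 9 and returns at 11; it homologates at the ester oxidation level under mild conditions. Horner–Wadsworth–Emmons reaction of 9 with triethyl phosphonoacetate under LiCl/DBU (MeCN, 0 °C) should give ethyl (2E,4R)-4-(tert-butyldimethylsilyloxymethyl)hex-2-enoate F7. DIBAL-H (CH2Cl2, −78 °C) gives (2E,4R)-4-(tert-butyldimethylsilyloxymethyl)hex-2-en-1-ol F8, and MnO2 (CH2Cl2, rt) gives 11.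

**Further compounds**

F1 | step 14 | 4-hydroxy-5-[cis-4-(tert-butyldimethylsilyloxy)-1-(triethylsilyloxy)cyclohexyl]pyridin-2(1H)-one | O=c1cc(O)c(c[nH]1)[C@]3(O[Si](CC)(CC)CC)CC[C@@H](O[Si](C)(C)C(C)(C)C)CC3
F2 | step 14 | 3-[(2E,4E,6E,8R)-8-(tert-butyldimethylsilyloxymethyl)deca-2,4,6-trienoyl]-4-hydroxy-5-[cis-4-(tert-butyldimethylsilyloxy)-1-(triethylsilyloxy)cyclohexyl]pyridin-2(1H)-one | CC[C@H](/C=C/C=C/C=C/C(=O)c1c(O)c([C@]3(O[Si](CC)(CC)CC)CC[C@@H](O[Si](C)(C)C(C)(C)C)CC3)c[nH]c1=O)CO[Si](C)(C)C(C)(C)C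
F3 | step 14 | 3-[(2E,4E,6E,8R)-8-(tert-butyldimethylsilyloxymethyl)deca-2,4,6-trienoyl]-2,4-bis(trimethylsilyloxy)-5-[cis-4-(tert-butyldimethylsilyloxy)-1-(triethylsilyloxy)cyclohexyl]pyridine | CC[C@H](/C=C/C=C/C=C/C(=O)c1c(O[Si](C)(C)C)c([C@]3(O[Si](CC)(CC)CC)CC[C@@H](O[Si](C)(C)C(C)(C)C)CC3)cnc1O[Si](C)(C)C)CO[Si](C)(C)C(C)(C)C
F4 | step 10 | 8-[4,6-bis(benzyloxy)pyridin-3-yl]-1,4-dioxaspiro[4.5]decan-8-ol | c1ccccc1COc1cc(OCc2ccccc2)c(cn1)C3(O)CCC4(CC3)OCCO4
F5 | step 10 | 4-[4,6-bis(benzyloxy)pyridin-3-yl]-4-hydroxycyclohexan-1-one | c1ccccc1COc1cc(OCc2ccccc2)c(cn1)C3(O)CCC(=O)CC3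
F6 | step 10 | cis-1-[4,6-bis(benzyloxy)pyridin-3-yl]cyclohexane-1,4-diol | c1ccccc1COc1cc(OCc2ccccc2)c(cn1)[C@]3(O)CC[C@@H](O)CC3
F7 | step 6 | ethyl (2E,4R)-4-(tert-butyldimethylsilyloxymethyl)hex-2-enoate | CC[C@H](/C=C/C(=O)OCC)CO[Si](C)(C)C(C)(C)C
F8 | step 6 | (2E,4R)-4-(tert-butyldimethylsilyloxymethyl)hex-2-en-1-ol | CC[C@H](/C=C/CO)CO[Si](C)(C)C(C)(C)C
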